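**Plan**

1. Retrosynthetic cuts, in order: the two O-benzyl groups and the alkyne oxidation level of the C5 side chain (one hydrogenation); the C5–C(sp) bond (Sonogashira at a C5–Cl handle); the C3–O bond (hydroboration–oxidation of a flav-3-ene); then the pair C4–C4a and O1–C8a together.
2. Enabling feature: C4a and C8a are ortho carbons of the A-ring, i.e. the two ends of an aryne triple bond, and O1–C2–C3–C4 of the pyran ring is the O=C–C=C of a cinnamaldehyde. The aldehyde O and C add across the aryne; 4π opening and oxa-6π closure then move O from C4 to C2.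
3. The C5 substituent next to C4a is carried as Cl: it polarises the aryne so that O adds to C8a, and it is later the cross-coupling handle for the bibenzyl chain.
4. Forward: o-silylaryl triflate (2 steps) plus O-benzylconiferaldehyde (1 step) give the racemic flav-3-ene in one cascade that builds the pyran ring and joins A- and B-ring halves.
5. Stereochemistry: C2 forms racemic in the electrocyclisation. A Cu-catalysed enantioselective hydroboration (kinetic resolution) consumes the (S)-chromene and adds boron anti to the aryl group, so oxidation gives the 2,3-trans (2R,3S) alcohol; no later step touches C2 or C3. The unreacted (R)-chromene should in principle be recyclable by photoracemisation through the reversible oxa-6π opening.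
6. Endgame: Sonogashira coupling brings in the third ring; a single hydrogenation saturates the alkyne and removes both benzyl groups.

Key step: step 4

Assumption: step 5 is written for the ligand antipode that consumes (S)-11; which antipode of Ph-BPE that is has to be fixed in a first run, and the mirror-image ligand is taken if the sense is opposite.

**Route**

Step 1
Reactants: 1 2-chloro-4-methoxyphenol
Product: 2 2-bromo-6-chloro-4-methoxyphenol
Conditions: NBS (1.05 equiv), i-Pr2NH (10 mol%), CH2Cl2, 0 °C → rt
Reagents that add atoms: N-bromosuccinimide, O=C1CCC(=O)N1Br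
Why: amine-mediated electrophilic ortho-bromination of a phenol, which should go to the only free position ortho to OH because the para position is blocked by OMe.

Step 2
Reactants: 2 2-bromo-6-chloro-4-methoxyphenol
Product: 5 2-chloro-4-methoxy-6-(trimethylsilyl)phenyl trifluoromethanesulfonate, via trimethylsilyl ether 3 (not isolated), via lithium 2-silylphenolate 4 (not isolated)
Conditions: HMDS, THF, 65 °C, then evaporate; n-BuLi, THF, −78 °C; Tf2O, −78 °C → rt
Reagents that add atoms: hexamethyldisilazane, C[Si](C)(C)N[Si](C)(C)C; trifluoromethanesulfonic anhydride, O=S(=O)(OS(=O)(=O)C(F)(F)F)C(F)(F)F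
Why: O-silylation, Br/Li exchange at C–Br (not C–Cl) with anionic 1,3 O→C silyl shift (retro-Brook rearrangement) and O-triflation, the standard one-pot entry to o-silylaryl triflate aryne precursors.

Step 3
Reactants: 6 coniferaldehyde, (2E)-3-(4-hydroxy-3-methoxyphenyl)prop-2-enal
Product: 7 (2E)-3-[4-(benzyloxy)-3-methoxyphenyl]prop-2-enal
Conditions: BnBr, K2CO3, DMF, rt
Reagents that add atoms: benzyl bromide, BrCc1ccccc1
Why: Williamson ether synthesis on the phenol; the benzyl ether is inert to fluoride, Cu–boryl and Pd(0) chemistry and leaves in the final hydrogenation.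

Step 4
Reactants: 5 2-chloro-4-methoxy-6-(trimethylsilyl)phenyl trifluoromethanesulfonate; 7 (2E)-3-[4-(benzyloxy)-3-methoxyphenyl]prop-2-enal
Product: 11 rac-2-[4-(benzyloxy)-3-methoxyphenyl]-5-chloro-7-methoxy-2H-chromene, via 3-chloro-5-methoxybenzyne 8 (not isolated), via styrylbenzoxete 9 (not isolated), via o-quinone methide 10 (not isolated)
Conditions: CsF (3 equiv), MeCN, rt, 5 (1.3 equiv) added slowly
Reagents that add atoms: none
Why: Fluoride removes the silyl group of 5 and triflate leaves, giving aryne 8, whose triple bond is polarised by the inductively withdrawing Cl on the neighbouring carbon so that the carbon that becomes C8a is the electrophilic end. The carbonyl O of 7 adds there and the aryl anion developing next to Cl collapses onto the carbonyl carbon (polar, stepwise [2+2]; the four-membered ring closes by anion–oxocarbenium recombination), so that O–C8a and C4–C4a form together in benzoxete 9. Strain-driven 4π electrocyclic ring opening gives o-quinone methide 10, and thermal disrotatory oxa-6π electrocyclisation of its O=C8a–C4a=C4–C3=C2 triene closes the pyran ring (O1–C2) and restores the aromatic A-ring. The closest known reaction type is the annulation of arynes with α,β-unsaturated aldehydes to 2H-chromenes, related to aryne insertion into the C=O bond of formamides. C2 is the only new stereocentre and forms without control (racemate), by design, since step 5 selects the enantiomer. The step needs regioselectivity (O to C8a, secured by the C5 chlorine, which the remote 7-OMe should oppose only weakly), chemoselectivity for C=O over C=C (the carbonyl oxygen is the most nucleophilic site of the enal towards the electrophilic aryne) and the chain-syn-to-C=O geometry of 10 (the other isomer clashes with the peri chlorine).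

Step 5
Reactants: 11 rac-2-[4-(benzyloxy)-3-methoxyphenyl]-5-chloro-7-methoxy-2H-chromene
Product: 13 (2R,3S)-2-[4-(benzyloxy)-3-methoxyphenyl]-5-chloro-7-methoxy-3,4-dihydro-2H-chromen-3-ol, via trans-3-boryl flavan 12 (not isolated)
Conditions: CuCl (5 mol%), Ph-BPE (6 mol%, antipode per assumption), NaOt-Bu (10 mol%), B2pin2 (0.55 equiv), MeOH (2 equiv), THF, 0 °C; then 30% H2O2, aq NaOH, 0 °C → rt; chromatography removes unreacted (R)-11
Reagents that add atoms: hydrogen peroxide, OO (the oxygen on C3); bis(pinacolato)diboron, CC1(C)OB(OC1(C)C)B1OC(C)(C)C(C)(C)O1 (its boron is only in intermediate 12)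
Why: copper-catalysed enantioselective hydroboration used as a kinetic resolution, in which Cu–boryl syn-addition across the styrenyl C3=C4 bond puts boron on C3 and copper on benzylic C4, anti to the C2 aryl group and only in the (S)-enantiomer matched to the ligand, so that protodecupration and stereoretentive C–B oxidation should give the 2,3-trans (2R,3S) alcohol.

Step 6
Reactants: 14 3-ethynylphenol
Product: 15 1-(benzyloxy)-3-ethynylbenzene
Conditions: BnBr, K2CO3, acetone, reflux
Reagents that add atoms: benzyl bromide, BrCc1ccccc1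
Why: Williamson ether synthesis; carbonate deprotonates the phenol but not the terminal alkyne.

Step 7
Reactants: 13 (2R,3S)-2-[4-(benzyloxy)-3-methoxyphenyl]-5-chloro-7-methoxy-3,4-dihydro-2H-chromen-3-ol; 15 1-(benzyloxy)-3-ethynylbenzene
Product: 16 (2R,3S)-2-[4-(benzyloxy)-3-methoxyphenyl]-5-{[3-(benzyloxy)phenyl]ethynyl}-7-methoxy-3,4-dihydro-2H-chromen-3-ol
Conditions: PdCl2(MeCN)2 (3 mol%), XPhos (9 mol%), Cs2CO3 (2.5 equiv), MeCN, 80 °C
Reagents that add atoms: none
Why: copper-free Sonogashira coupling of an aryl chloride with a bulky biaryl phosphine; the C5–Cl bond is meta to both ring oxygens, the free secondary alcohol should be tolerated and C2/C3 are not touched.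

Step 8
Reactants: 16 (2R,3S)-2-[4-(benzyloxy)-3-methoxyphenyl]-5-{[3-(benzyloxy)phenyl]ethynyl}-7-methoxy-3,4-dihydro-2H-chromen-3-ol
Product: 17 shanciol B, (2R,3S)-2-(4-hydroxy-3-methoxyphenyl)-5-[2-(3-hydroxyphenyl)ethyl]-7-methoxy-3,4-dihydro-2H-chromen-3-ol
Conditions: H2 (1 atm), 10% Pd/C, EtOAc–MeOH, rt
Reagents that add atoms: none
Why: catalytic hydrogenation should saturate the diaryl alkyne and hydrogenolyse both benzyl ethers, while the cyclic benzylic C2–O1 bond is kept under these mild conditions, as in debenzylation of flavan-3-ols.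

**Compound list**

1 | 2-chloro-4-methoxyphenol | COc1ccc(O)c(Cl)c1 | starting material
2 | 2-bromo-6-chloro-4-methoxyphenol | COc1cc(Cl)c(O)c(Br)c1 | intermediate
3 | (2-bromo-6-chloro-4-methoxyphenoxy)trimethylsilane | COc1cc(Cl)c(O[Si](C)(C)C)c(Br)c1 | intermediate
4 | lithium 2-chloro-4-methoxy-6-(trimethylsilyl)phenolate | COc1cc(Cl)c([O-])c([Si](C)(C)C)c1.[Li+] | intermediate
5 | 2-chloro-4-methoxy-6-(trimethylsilyl)phenyl trifluoromethanesulfonate | COc1cc(Cl)c(OS(=O)(=O)C(F)(F)F)c([Si](C)(C)C)c1 | intermediate
6 | coniferaldehyde, (2E)-3-(4-hydroxy-3-methoxyphenyl)prop-2-enal | COc1cc(/C=C/C=O)ccc1O | starting material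
7 | (2E)-3-[4-(benzyloxy)-3-methoxyphenyl]prop-2-enal | COc1cc(/C=C/C=O)ccc1OCc1ccccc1 | intermediate
8 | 3-chloro-5-methoxybenzyne (1-chloro-5-methoxycyclohexa-1,5-dien-3-yne) | COC1=CC#CC(Cl)=C1 | intermediate
9 | rac-2-{(E)-2-[4-(benzyloxy)-3-methoxyphenyl]ethenyl}-3-chloro-5-methoxy-2H-1-benzoxete | COc1cc(Cl)c2c(c1)OC2/C=C/c1ccc(OCc2ccccc2)c(OC)c1 | intermediate
10 | 6-{(2E)-3-[4-(benzyloxy)-3-methoxyphenyl]prop-2-en-1-ylidene}-5-chloro-3-methoxycyclohexa-2,4-dien-1-one, chain on the side of the C=O | COC1=CC(=O)/C(=C\C=C\c2ccc(OCc3ccccc3)c(OC)c2)C(Cl)=C1 | intermediate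
11 | rac-2-[4-(benzyloxy)-3-methoxyphenyl]-5-chloro-7-methoxy-2H-chromene | COc1cc(Cl)c2c(c1)OC(c1ccc(OCc3ccccc3)c(OC)c1)C=C2 | intermediate
12 | 2-{(2S,3S)-2-[4-(benzyloxy)-3-methoxyphenyl]-5-chloro-7-methoxy-3,4-dihydro-2H-chromen-3-yl}-4,4,5,5-tetramethyl-1,3,2-dioxaborolane (2,3-trans) | COc1cc(Cl)c2c(c1)O[C@H](c1ccc(OCc3ccccc3)c(OC)c1)[C@@H](B1OC(C)(C)C(C)(C)O1)C2 | intermediate
13 | (2R,3S)-2-[4-(benzyloxy)-3-methoxyphenyl]-5-chloro-7-methoxy-3,4-dihydro-2H-chromen-3-ol (2,3-trans) | COc1cc(Cl)c2c(c1)O[C@H](c1ccc(OCc3ccccc3)c(OC)c1)[C@@H](O)C2 | intermediate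
14 | 3-ethynylphenol | C#Cc1cccc(O)c1 | starting material
15 | 1-(benzyloxy)-3-ethynylbenzene | C#Cc1cccc(OCc2ccccc2)c1 | intermediate
16 | (2R,3S)-2-[4-(benzyloxy)-3-methoxyphenyl]-5-{[3-(benzyloxy)phenyl]ethynyl}-7-methoxy-3,4-dihydro-2H-chromen-3-ol | COc1cc(C#Cc3cccc(OCc4ccccc4)c3)c2c(c1)O[C@H](c1ccc(OCc3ccccc3)c(OC)c1)[C@@H](O)C2 | intermediate
17 | shanciol B, (2R,3S)-2-(4-hydroxy-3-methoxyphenyl)-5-[2-(3-hydroxyphenyl)ethyl]-7-methoxy-3,4-dihydro-2H-chromen-3-ol | COc1cc(CCc2cccc(O)c2)c2c(c1)O[C@H](c1ccc(O)c(OC)c1)[C@@H](O)C2 | target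

**Step count and risks**

Total steps: 8. Longest linear sequence: 6 (steps 1, 2, 4, 5, 7, 8).

Steps most likely to fail:

1. Step 4. The aryne may be lost to competing pathways: addition of the carbonyl oxygen at the wrong aryne carbon, [2+2] or ene reaction at the C=C bond, or capture of the o-quinone methide by a second aryne. Fallback, setting out from 7 and returning at 11: 7 is condensed with commercial 3-chloro-5-methoxyphenol (COc1cc(O)cc(Cl)c1) using phenylboronic acid and catalytic acetic acid in refluxing toluene with removal of water. The boron-templated, ortho-specific hydroxyalkylation should occur between OH and Cl (para to OMe) and give 4-{(E)-2-[4-(benzyloxy)-3-methoxyphenyl]ethenyl}-5-chloro-7-methoxy-2-phenyl-4H-1,3,2-benzodioxaborinine F1. On continued heating F1 should fragment to the same o-quinone methide 10, which closes to 11. This builds the pyran ring from a phenol that already carries O1, without an aryne.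

2. Step 5. Borylcupration of the electron-rich styrenyl bond next to the peri chlorine may be slow, or the two enantiomers may be discriminated poorly. Fallback, setting out from 11 and returning at 13: uncatalysed hydroboration of racemic 11 with BH3·SMe2 in THF followed by H2O2/NaOH should add boron to C3 anti to the aryl group and give rac-(2R*,3S*)-2-[4-(benzyloxy)-3-methoxyphenyl]-5-chloro-7-methoxy-3,4-dihydro-2H-chromen-3-ol F2. F2 is then resolved by preparative chromatography on a chiral stationary phase to give 13.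

3. Step 7. Oxidative addition into the ortho-substituted C–Cl bond may be slow, with competing oligomerisation of the alkyne. Fallback, setting out from 15 (with 13) and returning at 17: Lindlar semi-hydrogenation of 15 gives 1-(benzyloxy)-3-ethenylbenzene F3. Hydroboration with 9-BBN gives 9-{2-[3-(benzyloxy)phenyl]ethyl}-9-borabicyclo[3.3.1]nonane F4, used in solution. B-alkyl Suzuki–Miyaura coupling of F4 with 13 (Pd(OAc)2, RuPhos, K3PO4, THF–H2O, 70 °C) gives (2R,3S)-2-[4-(benzyloxy)-3-methoxyphenyl]-5-{2-[3-(benzyloxy)phenyl]ethyl}-7-methoxy-3,4-dihydro-2H-chromen-3-ol F5. Hydrogenolysis of F5 under the conditions of step 8 gives 17.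

**Further compounds**

F1 | step 4 | 4-{(E)-2-[4-(benzyloxy)-3-methoxyphenyl]ethenyl}-5-chloro-7-methoxy-2-phenyl-4H-1,3,2-benzodioxaborinine | COc1cc(Cl)c2c(c1)OB(c1ccccc1)OC2/C=C/c1ccc(OCc2ccccc2)c(OC)c1
F2 | step 5 | rac-(2R*,3S*)-2-[4-(benzyloxy)-3-methoxyphenyl]-5-chloro-7-methoxy-3,4-dihydro-2H-chromen-3-ol (both enantiomers) | COc1cc(Cl)c2c(c1)O[C@H](c1ccc(OCc3ccccc3)c(OC)c1)[C@@H](O)C2.COc1cc(Cl)c2c(c1)O[C@@H](c1ccc(OCc3ccccc3)c(OC)c1)[C@H](O)C2
F3 | step 7 | 1-(benzyloxy)-3-ethenylbenzene | C=Cc1cccc(OCc2ccccc2)c1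
F4 | step 7 | 9-{2-[3-(benzyloxy)phenyl]ethyl}-9-borabicyclo[3.3.1]nonane | C(Cc1cccc(OCc2ccccc2)c1)B1C2CCCC1CCC2
F5 | step 7 | (2R,3S)-2-[4-(benzyloxy)-3-methoxyphenyl]-5-{2-[3-(benzyloxy)phenyl]ethyl}-7-methoxy-3,4-dihydro-2H-chromen-3-ol | COc1cc(CCc3cccc(OCc4ccccc4)c3)c2c(c1)O[C@H](c1ccc(OCc3ccccc3)c(OC)c1)[C@@H](O)C2
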